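In a one-step world you ask two things of a flask, where the step stops and how long it takes to get there, and this flask, for all its steps, takes the same two questions.

    starting material + coupling partner → intermediate + released group (k1 = 5600 /M/s, Ea1 = 29.0 kJ/mol)
    intermediate ⇌ target (K2 = 3.0, k2 = 0.71 /s, Ea2 = 96.0 kJ/mol, ΔH2 = −32.0 kJ/mol)
    intermediate ⇌ isomer of the product A (K3 = 2.6, k3 = 0.19 /s, Ea3 = 92.0 kJ/mol, ΔH3 = −69.0 kJ/mol)
    2 coupling partner → self-condensation product (k4 = 28 /M/s, Ea4 = 56.0 kJ/mol)
    target ⇌ isomer of the product B (K5 = 14, k5 = 0.16 /s, Ea5 = 88.0 kJ/mol, ΔH5 = 60.0 kJ/mol)
    (constants at 110 °C)

| flask | starting material | coupling partner | temperature | time |
|---|---|---|---|---|
| south-east | 0.20 mM | 1.00 mM | 120 °C | 12 s |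
| west | 0.20 mM | 1.00 mM | 110 °C | 12 s |

* which of these there is most of at the end, counted by the starting material in it, south-east (target / isomer of the product A / isomer of the product B / intermediate)
* which of these there is most of at the end, counted by the starting material in it, west (target / isomer of the product A / isomer of the product B / intermediate)
* how much there is at the end of the one of these that leads, in percent of the starting material charged: south-east
* how much there is at the end of the one of these that leads, in percent of the starting material charged: west

- a doubled species enters its step squared and goes two at a time
- the list of constants is for 110 °C, to be carried to other temperatures by the activation energies and enthalpies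

My reckoning starts with the coupling. In west the starting material has a half-life of 0.12 s, while self-condensation alone would halve the coupling partner in 17.9 s, so the coupling finishes first. That leaves one material in four forms.

At rest they stand as one part intermediate, the target's constant in parts of target, the constant of isomer of the product A in parts of that isomer, and for isomer of the product B the target's parts times the constant of the step from target. Its share of those parts is the ceiling.

Now the pace. Intermediate, target and isomer of the product A trade among themselves as a pool (a pre-equilibrium), and material leaves that pool through the target. In west intermediate goes to target with a half-life of 0.98 s, and the drain below takes 8.24 s, which is longer. That figure is the drain half-life: ln(2) over the sum of the target's share of the pool times the forward constant to isomer of the product B, plus the backward constant. The amount at the end is the ceiling times the part of the gap closed, and that part depends on the ratio of the time, 12 s, to this half-life.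

| flask | ceiling | drain half-life | my amount of isomer of the product B |
|---|---|---|---|
| south-east | 91.6% | 4.08 s | 79.7% |
| west | 86.4% | 8.24 s | 54.9% |

The target and isomer of the product B relax between themselves in 2.05 s in south-east, which is short against 12 s. But that holds for the target by itself, and the target is part of a pool, so the drain half-life there is longer. In west my amount is more than the remainder, so I name isomer of the product B as leader in both flasks.

The forecast also names isomer of the product B and isomer of the product B, at 72% in south-east and 51% in west, holding that in the warmer flask “the faster rates outweigh the small amount of material held back in isomer A”. Its south-east figure stands below mine.

The simulation gives isomer of the product B at 73.4% in south-east and isomer of the product B at 52.6% in west. My reckoning ran ahead of both, by 6.3 percentage points and 2.3 points. Neither flask has come to rest: at 120 s isomer of the product B reaches 91.6% in south-east and 86.1% in west, beside ceilings of 91.6% and 86.4%. South-east still has 18 points to gain and west 33 points.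

The forecast's leader does change in a flask colder than south-east. In a flask like south-east kept at 95 °C, the ceiling is 71.3% and the half-life 24.9 s, longer than 12 s, which gives 20.2% of isomer of the product B. The simulation gives 22.7% there, and target leads at 42.5%.

(The numbers are invented; the run is a simulation.)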